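Start at the ceiling.

| flask | substrate | enzyme | remark | time |
|---|---|---|---|---|
| eta | 0.10 M | 85 µM | run made earlier |  |
| zeta | 0.14 M | 85 µM | run made earlier |  |
| beta | 0.22 M | 85 µM | run made earlier |  |
| Tuesday's | 0.10 M | 85 µM | one stirred flow tank at steady state, fed with the mixture as stated, mean residence time 2.5 h |  |
| Saturday's | 0.10 M | 85 µM | a closed flask charged with all of it at once and left for 2.5 h | 2.5 h |
| Sunday's | 0.10 M (fed, over 2.00 h) | 85 µM | all but substrate at the start; substrate goes in evenly over 2.00 h, the run ends at 2.5 h | 2.5 h |
| Friday's | 0.10 M | 85 µM | a single well-mixed tank run continuously and read at steady state, 7.50 h in it on average |  |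

- eta (time / min: product / %): 15.0: 6.7; 30.0: 11.6; 50.0: 19.2; 60.0: 23.3; 80.0: 28.3; 90.0: 32.8
- zeta (time / h: product / %): 0.200: 3.1; 0.333: 6.4; 0.500: 8.9; 0.833: 13.0; 1.50: 24.3; 2.50: 40.1
- beta (time / h: product / %): 0.167: 3.3; 0.500: 5.4; 0.833: 10.7; 1.33: 14.9; 2.00: 23.7; 2.50: 28.9

(scatter of a reading: 1 percentage point)

- the stated concentrations are those of everything mixed, before any reaction; amounts are the same in each set-up
- the numbers in the tables scatter with a standard deviation of 1 percentage point
- the feed brings no volume worth counting
- the earlier runs were made in a closed, stirred flask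

1. order of the set-ups by the amount of product at the outlet or at the end, in percent of the substrate put in, highest first (Tuesday's / Saturday's / Sunday's / Friday's)
2. amount of product at the outlet or at the end, in percent of the substrate put in, Tuesday's
3. amount of product at the outlet or at the end, in percent of the substrate put in, Saturday's
4. amount of product at the outlet or at the end, in percent of the substrate put in, Sunday's
5. amount of product at the outlet or at the end, in percent of the substrate put in, Friday's

What do the closed runs show? Product climbs nearly straight in eta, zeta and beta. Mean rates: beta gives 0.0254 M h⁻¹ at a mean c(substrate) of 0.188 M, zeta 0.0225 M h⁻¹ at 0.112 M.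

And what do you make of that? c(substrate) differs by a factor 1.68, the rate by 1.13, so I treat the rate as a ceiling with a small correction. The pair, read as rate = V·c/(K + c), gives a ceiling V of 0.0316 M h⁻¹ and K = 0.0454 M. I call K the debt scale: the c(substrate) at which the rate is half the ceiling, the apparent Michaelis constant. Both are readings and carry the scatter of 1 percentage point.

What is the debt? It is the product lost against V·t. On that rate law, a closed flask owes K·ln(charge/c), and a steady tank owes K·product/c, with t its mean residence time.

Then Saturday's? Try half the charge: the debt is 0.0315 M, and the sum overshoots V·t by 0.00256 M. Taking that back, with its own debt relief, leaves 0.0487 M, or 48.7%.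

And the tanks? Tuesday's has the same 2.5 h, on average, and its balance gives c(substrate) = 0.0563 M, so 43.7%. Friday's tank, at 7.50 h on average, gives 77.8%.

Sunday's? Sunday's feed of 0.0500 M h⁻¹ outruns V, yet its c(substrate), starting from zero, needs at least 0.908 h to reach K. I place it last, without a figure.

The forecast gave Friday's > Saturday's > Tuesday's > Sunday's, with 44%, 49%, 37% and 78% in the order Tuesday's, Saturday's, Sunday's, Friday's, and said: “This looks like saturating Michaelis–Menten kinetics.”

The flask gives Friday's > Saturday's > Tuesday's > Sunday's: Tuesday's 46.6%, Saturday's 51.6%, Sunday's 39.2%, Friday's 80.3%.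

    substrate + enzyme ⇌ complex (K = 12.0 M⁻¹, k = 2.50 × 10⁵ M⁻¹ h⁻¹)
    complex → enzyme + product (k = 730 h⁻¹)
    2 complex ⇌ resting dimer, settled at all times (K = 14000 M⁻¹)

Saturday's flask ends with 48.4% of its substrate. Its debt is then 0.0329 M, and with the product the sum is 0.0845 M against a V·t of 0.0790 M. Friday's tank holds c(substrate) = 0.0197 M, so its debt is 0.185 M, and the sum is 0.266 M against a V·t of 0.237 M.

Readings and results are calculated on assumed constants; noise was put on by code.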